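**Plan**

1. Retrosynthesis: the C10 angelate and C6 anisate C–O bonds are cut first. The C8 methyl is traced back to an ester, and the 4β‑OH/5α‑H/6α‑OH triad to the 4‑en‑6‑one 11 (epoxidation, reductive C5–O cleavage, hydroxyl‑directed reduction), itself the Stork–Danheiser product of vinylogous ester 9.
2. Ring B of 9 is cut at C7–C8 and C10–C1 in one formal [4+3] operation: 2‑alkoxydiene 3 (ring A already present; C7=C6–C5=C1) plus the three‑carbon rhodium vinylcarbenoid from vinyldiazoacetate 7 (C8–C9=C10).
3. Enabling feature: in ring B the C8=C9 alkene and the oxygenated C6 (a C5=C6 enol ether one step earlier) flank the C7 methylene as a skipped 1,4‑diene with an allylic oxygen on C10. This is the signature of a cis‑divinylcyclopropane rearrangement whose vinyl terminus is an enol ether.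
4. Forward order: ring A is bought (bromoenone 1); diene 3 and diazo ester 7 take one and two steps; ring B closes in step 4; isopropyl group, oxygen pattern, C8 methyl and the two esters follow.
5. Stereochemistry: absolute configuration from the chiral dirhodium catalyst in the cyclopropanation; C1 and C10 from the boat Cope rearrangement of the E enol ether; C4 from epoxidation anti to the C10 arm; C5 from enolate protonation; C6 from intramolecular hydride delivery by the 4β‑hydroxyl.

Key step: step 4

Remark (locants): C1 = quaternary ring‑fusion carbon (methyl C15), C2 and C3 = ring A methylenes, C4 = carbinol carbon (isopropyl), C5 = ring‑fusion CH, then around ring B C6 (O‑anisoyl), C7 (CH2), C8 (methyl C14), C9 (=CH), C10 (O‑angeloyl); ring A = five‑membered ring, ring B = seven‑membered ring; β = the face of the C1 methyl, α = the opposite face.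
Assumption: Rh2(S‑DOSP)4 is taken to be the catalyst enantiomer that delivers the carbenoid to the required face of C6=C7 (extrapolated from the sense known for simple alkenes); the enantiomeric catalyst would be used if the substrate followed the opposite sense.

**Route**

Step 1
Reactants: 1 2‑bromo‑3‑methylcyclopent‑2‑en‑1‑one; 2 tributyl(1‑ethoxyvinyl)stannane
Product: 3 2‑(1‑ethoxyvinyl)‑3‑methylcyclopent‑2‑en‑1‑one
Conditions: Pd(PPh3)4 (5 mol %), CuI (10 mol %), toluene, 100 °C; Et3N‑deactivated silica
Reagents that add atoms: none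
Why: Stille cross‑coupling at the C(sp2)–Br bond of the α‑bromoenone installs the 2‑alkoxydiene without touching the enone; no stereocentre is formed.

Step 2
Reactants: 4 ethyl diazoacetate; 5 (tert‑butyldimethylsilyloxy)acetaldehyde
Product: 6 ethyl 4‑(tert‑butyldimethylsilyloxy)‑2‑diazo‑3‑hydroxybutanoate (racemic)
Conditions: DBU (10 mol %), MeCN, 0 °C → rt
Reagents that add atoms: none
Why: DBU‑catalysed aldol‑type addition of the acidic diazo C–H to the aldehyde should give the β‑hydroxy‑α‑diazo ester; the racemic carbinol centre is removed in step 3.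

Step 3
Reactants: 6 ethyl 4‑(tert‑butyldimethylsilyloxy)‑2‑diazo‑3‑hydroxybutanoate
Product: 7 ethyl (E)‑4‑(tert‑butyldimethylsilyloxy)‑2‑diazobut‑3‑enoate
Conditions: POCl3, Et3N, CH2Cl2, 0 °C; used fresh
Reagents that add atoms: none
Why: Dehydration through the dichlorophosphate (base‑induced β‑elimination) should give the conjugated vinyldiazoacetate, the E enol ether being the less strained and expected major isomer.

Step 4
Reactants: 3 2‑(1‑ethoxyvinyl)‑3‑methylcyclopent‑2‑en‑1‑one; 7 ethyl (E)‑4‑(tert‑butyldimethylsilyloxy)‑2‑diazobut‑3‑enoate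
Product: 9 bicyclic vinylogous ester (C4 ketone; C5=C6 enol ether with 6‑OEt; C8=C9 with 8‑CO2Et; 10α‑OTBS; 1β‑methyl), via cis‑divinylcyclopropane 8 (not isolated)
Conditions: Rh2(S‑DOSP)4 (1 mol %), hexanes–PhCF3, −40 °C → rt, slow addition of 7; then toluene, 80 °C
Reagents that add atoms: none
Why: Rh2(S‑DOSP)4 converts 7 into a donor/acceptor rhodium vinylcarbenoid, which cyclopropanates the electron‑rich 1‑ethoxyvinyl alkene C6=C7 of 3 (bonds C8–C7 and C8–C6) to give cis‑divinylcyclopropane 8; on warming, 8 undergoes the divinylcyclopropane–cycloheptadiene (Cope) rearrangement, in which C10–C1 forms and the transient C8–C6 bond breaks, so that C7–C8 and C10–C1 are the two bonds made overall. The closest known reaction type is the tandem cyclopropanation/Cope rearrangement (formal [4+3] cycloaddition) of vinyldiazoacetates with dienes, oxygenated dienes included. The three‑membered ring closes by concerted carbenoid [2+1] addition, and ring B by a [3,3]‑sigmatropic shift through the boat transition state that the cis‑cyclopropane enforces. The absolute configuration is set by the catalyst, which delivers C8 to the face of C6=C7 that becomes the α side, and the boat geometry transfers it to the quaternary C1 (C10 bonded α, methyl left β); C10 is controlled by the E geometry of the silyl enol ether, whose oxygen ends on the side of the outward ring carbon C2 and trans to the inward methyl, i.e. 10α. The step needs site selectivity for C6=C7 over the tetrasubstituted enone alkene C1=C5 (secured by the nucleophilicity of the enol ether), the cis arrangement of the two alkenyl groups on the cyclopropane (the π‑substituent of the alkene sits on the side of the carbenoid donor group), and seven‑ over five‑membered ring closure (favoured by the non‑polar solvent, which suppresses zwitterionic opening of the donor–acceptor cyclopropane); the inward methyl on C1 only slows the Cope step, hence the heating.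

Step 5
Reactants: 9 bicyclic vinylogous ester
Product: 11 4‑en‑6‑one (C4=C5 bearing isopropyl on C4; C6 ketone; C8=C9 with 8‑CO2Et; 10α‑OTBS; 1β‑methyl), via tertiary allylic alcohol 10 (not isolated)
Conditions: iPrMgCl, CeCl3, THF, −78 → 0 °C; then 10% aq. oxalic acid, THF, 0 °C
Reagents that add atoms: isopropylmagnesium chloride CC(C)[Mg]Cl; water O
Why: Stork–Danheiser transposition: CeCl3‑promoted 1,2‑addition to the vinylogous‑ester carbonyl C4 (faster than addition to the conjugated ethyl ester at low temperature) gives 10, whose acid‑induced ionisation and enol ether hydrolysis move the carbonyl to C6 and the alkene to C4=C5; the C4 carbinol centre is destroyed, so its configuration does not matter.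

Step 6
Reactants: 11 4‑en‑6‑one
Product: 12 4β,5β‑epoxy‑6‑ketone (4α‑isopropyl; 8‑CO2Et; 10α‑OTBS)
Conditions: dimethyldioxirane (acetone solution), CH2Cl2, 0 °C → rt
Reagents that add atoms: dimethyldioxirane CC1(C)OO1
Why: Electrophilic epoxidation under neutral conditions (which avoid base‑induced conjugation of the β,γ C8=C9 alkene) should occur at the tetrasubstituted C4=C5 alkene and not at the enoate, with oxygen delivered to the β face, anti to the C10 arm whose pseudoaxial silyloxy group covers the α face of ring A; this fixes the C4–O bond as β.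

Step 7
Reactants: 12 4β,5β‑epoxy‑6‑ketone
Product: 13 β‑hydroxy ketone (4β‑OH, 4α‑isopropyl, 5α‑H, C6 ketone; 8‑CO2Et; 10α‑OTBS)
Conditions: SmI2 (2.2 equiv), THF–MeOH, −78 °C; pH 7 phosphate buffer
Reagents that add atoms: none
Why: SmI2 reduction of the α,β‑epoxy ketone (ketyl formation, cleavage of the Cα–O bond C5–O) gives the samarium aldolate with the 4β C–O bond intact, and protonation of the enolate carbon C5 by MeOH from the α face (the β face being covered by the trivalent samarium bridging O4 and O6) should give the trans ring fusion, which also places C6 anti to the isopropyl group.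

Step 8
Reactants: 13 β‑hydroxy ketone
Product: 14 4β,6α‑diol ethyl ester (5α‑H; 8‑CO2Et; 10α‑OTBS)
Conditions: Me4NBH(OAc)3, MeCN–AcOH, −30 °C
Reagents that add atoms: none
Why: Evans–Saksena reduction: the triacetoxyborohydride exchanges an acetate for the tertiary 4β‑hydroxyl and delivers hydride intramolecularly to the β face of the C6 carbonyl through a six‑membered transition state, giving the 1,3‑anti diol (6α‑OH, H6 β) and leaving ester and alkene untouched.

Step 9
Reactants: 14 4β,6α‑diol ethyl ester
Product: 15 triol (4β‑OH, 6α‑OH, hydroxymethyl on C8; 10α‑OTBS)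
Conditions: iBu2AlH (5 equiv), CH2Cl2, −78 → 0 °C; aq. potassium sodium tartrate
Reagents that add atoms: none
Why: iBu2AlH reduces the conjugated ethyl ester by 1,2‑addition to the primary allylic alcohol once the two hydroxyls are aluminium alkoxides; silyl ether and trisubstituted alkene are inert.

Step 10
Reactants: 15 triol
Product: 16 allylic chloride (chloromethyl on C8; 4β‑OH, 6α‑OH; 10α‑OTBS)
Conditions: N‑chlorosuccinimide, Me2S, CH2Cl2, −20 → 0 °C
Reagents that add atoms: N‑chlorosuccinimide O=C1CCC(=O)N1Cl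
Why: Corey–Kim chlorination converts the allylic alcohol to the chloride by SN2 displacement of its alkoxysulfonium ion under neutral conditions, while the non‑allylic secondary and tertiary hydroxyls are returned unchanged on work‑up.

Step 11
Reactants: 16 allylic chloride
Product: 17 diol (C8 methyl; 4β‑OH, 6α‑OH; 10α‑OTBS)
Conditions: LiEt3BH, THF, 0 °C → rt
Reagents that add atoms: none
Why: LiEt3BH should displace the primary allylic chloride by direct SN2 hydride attack, giving the C8 methyl group without transposing the C8=C9 alkene; the hydroxyls are only deprotonated.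

Step 12
Reactants: 17 diol; 18 4‑methoxybenzoyl chloride
Product: 19 6α‑(4‑methoxybenzoate) of 17 (4β‑OH free; 10α‑OTBS)
Conditions: Et3N, DMAP (cat.), CH2Cl2, 0 °C → rt
Reagents that add atoms: none
Why: DMAP‑catalysed acylation should take place only at the equatorial secondary 6α‑hydroxyl, the tertiary 4‑hydroxyl being too hindered and O10 being silylated.

Step 13
Reactants: 19 6α‑(4‑methoxybenzoate) silyl ether
Product: 20 10α‑alcohol (6α‑(4‑methoxybenzoyloxy), 4β‑OH, 10α‑OH)
Conditions: HF·pyridine, pyridine, THF, 0 °C → rt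
Reagents that add atoms: none
Why: Fluoride‑mediated Si–O cleavage under buffered conditions removes the secondary TBS ether without acyl migration, hydrolysis of the aryl ester or ionisation of the tertiary alcohol.

Step 14
Reactants: 20 10α‑alcohol; 21 angelic acid ((Z)‑2‑methylbut‑2‑enoic acid)
Product: 23 target CNP0168729.1, via mixed anhydride 22 (not isolated)
Conditions: 2,4,6‑trichlorobenzoyl chloride, Et3N, toluene, rt; then 20, 80 °C
Reagents that add atoms: none
Why: Yamaguchi‑type esterification: mixed anhydride 22 acylates the hindered secondary allylic 10α‑hydroxyl on heating without DMAP, conditions chosen because they transfer the (Z)‑2‑methylbut‑2‑enoyl group without isomerisation to the tiglate; the tertiary hydroxyl does not react.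

**Compound list**

1 | 2‑bromo‑3‑methylcyclopent‑2‑en‑1‑one | CC1=C(Br)C(=O)CC1 | starting material
2 | tributyl(1‑ethoxyvinyl)stannane | CCOC(=C)[Sn](CCCC)(CCCC)CCCC | starting material
3 | 2‑(1‑ethoxyvinyl)‑3‑methylcyclopent‑2‑en‑1‑one | CCOC(=C)C1=C(C)CCC1=O | intermediate
4 | ethyl diazoacetate | CCOC(=O)C=[N+]=[N-] | starting material
5 | (tert‑butyldimethylsilyloxy)acetaldehyde | CC(C)(C)[Si](C)(C)OCC=O | starting material
6 | ethyl 4‑(tert‑butyldimethylsilyloxy)‑2‑diazo‑3‑hydroxybutanoate (racemic) | CCOC(=O)C(=[N+]=[N-])C(O)CO[Si](C)(C)C(C)(C)C | intermediate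
7 | ethyl (E)‑4‑(tert‑butyldimethylsilyloxy)‑2‑diazobut‑3‑enoate | CCOC(=O)C(=[N+]=[N-])/C=C/O[Si](C)(C)C(C)(C)C | intermediate
8 | ethyl 2‑ethoxy‑2‑(2‑methyl‑5‑oxocyclopent‑1‑en‑1‑yl)‑1‑[(E)‑2‑(tert‑butyldimethylsilyloxy)vinyl]cyclopropane‑1‑carboxylate, cyclopentenyl and silyloxyvinyl groups cis (not isolated) | CCOC(=O)[C@]1(/C=C/O[Si](C)(C)C(C)(C)C)C[C@@]1(OCC)C2=C(C)CCC2=O | intermediate
9 | bicyclic vinylogous ester: C4 ketone, C5=C6 enol ether (6‑OEt), C8=C9 with 8‑CO2Et, 10α‑OTBS, 1β‑methyl | CC(C)(C)[Si](C)(C)O[C@@H]1C=C(C(=O)OCC)CC(OCC)=C2[C@]1(C)CCC2=O | intermediate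
10 | tertiary allylic alcohol: 9 with C4(OH)(isopropyl) in place of the C4 ketone, either C4 epimer (not isolated) | CC(C)(C)[Si](C)(C)O[C@@H]1C=C(C(=O)OCC)CC(OCC)=C2[C@]1(C)CCC2(O)C(C)C | intermediate
11 | 4‑en‑6‑one: C4=C5 with isopropyl on C4, C6 ketone, C8=C9 with 8‑CO2Et, 10α‑OTBS, 1β‑methyl | CC(C)(C)[Si](C)(C)O[C@@H]1C=C(C(=O)OCC)CC(=O)C=2[C@]1(C)CCC=2C(C)C | intermediate
12 | 4β,5β‑epoxy‑6‑ketone (4α‑isopropyl, 8‑CO2Et, 10α‑OTBS) | CC(C)(C)[Si](C)(C)O[C@@H]1C=C(C(=O)OCC)CC(=O)[C@@]23[C@]1(C)CC[C@@]2(O3)C(C)C | intermediate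
13 | β‑hydroxy ketone: 4β‑OH, 4α‑isopropyl, 5α‑H (trans fusion), C6 ketone, 8‑CO2Et, 10α‑OTBS | CC(C)(C)[Si](C)(C)O[C@@H]1C=C(C(=O)OCC)CC(=O)[C@@H]2[C@]1(C)CC[C@@]2(O)C(C)C | intermediate
14 | 4β,6α‑diol ethyl ester (5α‑H, 8‑CO2Et, 10α‑OTBS) | CC(C)(C)[Si](C)(C)O[C@@H]1C=C(C(=O)OCC)C[C@H](O)[C@@H]2[C@]1(C)CC[C@@]2(O)C(C)C | intermediate
15 | triol: 4β‑OH, 6α‑OH, hydroxymethyl on C8, 10α‑OTBS | CC(C)(C)[Si](C)(C)O[C@@H]1C=C(CO)C[C@H](O)[C@@H]2[C@]1(C)CC[C@@]2(O)C(C)C | intermediate
16 | allylic chloride: chloromethyl on C8, 4β‑OH, 6α‑OH, 10α‑OTBS | CC(C)(C)[Si](C)(C)O[C@@H]1C=C(CCl)C[C@H](O)[C@@H]2[C@]1(C)CC[C@@]2(O)C(C)C | intermediate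
17 | diol: C8 methyl, 4β‑OH, 6α‑OH, 10α‑OTBS | CC(C)(C)[Si](C)(C)O[C@@H]1C=C(C)C[C@H](O)[C@@H]2[C@]1(C)CC[C@@]2(O)C(C)C | intermediate
18 | 4‑methoxybenzoyl chloride | COc1ccc(cc1)C(Cl)=O | starting material
19 | 6α‑(4‑methoxybenzoate) of 17 (4β‑OH, 10α‑OTBS) | CC(C)(C)[Si](C)(C)O[C@@H]1C=C(C)C[C@H](OC(=O)c2ccc(OC)cc2)[C@@H]2[C@]1(C)CC[C@@]2(O)C(C)C | intermediate
20 | 10α‑alcohol: 6α‑(4‑methoxybenzoyloxy), 4β‑OH, 10α‑OH | O[C@@H]1C=C(C)C[C@H](OC(=O)c2ccc(OC)cc2)[C@@H]2[C@]1(C)CC[C@@]2(O)C(C)C | intermediate
21 | angelic acid, (Z)‑2‑methylbut‑2‑enoic acid | C/C=C(/C)C(=O)O | starting material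
22 | (Z)‑2‑methylbut‑2‑enoic 2,4,6‑trichlorobenzoic anhydride (not isolated) | C/C=C(/C)C(=O)OC(=O)c1c(Cl)cc(Cl)cc1Cl | intermediate
23 | (3R,3aS,4S,8R,8aS)‑3‑hydroxy‑6,8a‑dimethyl‑8‑{[(2Z)‑2‑methylbut‑2‑enoyl]oxy}‑3‑(propan‑2‑yl)‑1,2,3,3a,4,5,8,8a‑octahydroazulen‑4‑yl 4‑methoxybenzoate | C/C=C(/C)C(=O)O[C@@H]1C=C(C)C[C@H](OC(=O)c2ccc(OC)cc2)[C@@H]2[C@]1(C)CC[C@@]2(O)C(C)C | target

**Step count and risks**

Total: 14 steps. Longest linear sequence: 13 steps (steps 2–14, from 4 and 5).

Steps most likely to fail:

Step 4. The donor–acceptor cyclopropane 8 may open heterolytically (alkoxy‑stabilised cation at C6, ester‑stabilised anion at C8) and then close to a five‑membered ring or lose the configuration set by the catalyst; enantioface selection at a 1,1‑disubstituted enol ether may also be poor. The fallback sets out from 1 and 7 and returns at 11. Stille coupling of 1 with tributyl(vinyl)stannane, Bu3SnCH=CH2 (Pd(PPh3)4, CuI), would give 3‑methyl‑2‑vinylcyclopent‑2‑en‑1‑one F1. Its unsubstituted vinyl group would react with 7 and Rh2(S‑DOSP)4 to give the donor‑free cis‑divinylcyclopropane F2, which can only rearrange by the concerted Cope pathway to the bicyclic enone F3 (C4 ketone, C5=C6). CeCl3‑promoted addition of iPrMgCl would give the tertiary allylic alcohol F4, and Babler–Dauben oxidative transposition with pyridinium chlorochromate, C5H5NH[CrO3Cl], would move the oxygen to C6 and the alkene to C4=C5, which is 11.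

Step 7. The enolate carbon C5 may be protonated from the β face, giving the cis ring fusion; correction by equilibration is not available because base would move the C8=C9 alkene into conjugation with the C6 ketone. The fallback sets out from 12 and returns at 13. Reduction of 12 with NaBH4/CeCl3 in MeOH (hydride entering anti to the epoxide oxygen) would give the cis‑epoxy alcohol F5 (4β,5β‑epoxide, 6β‑OH). With BF3·OEt2 in CH2Cl2 at −78 °C this should undergo a semipinacol 1,2‑hydride shift: H6, anti‑periplanar to the C5–O bond, migrates to C5 with inversion (5α‑H) while C6 becomes the ketone and O4 stays β, which is 13.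

Step 6. Oxygen transfer may take place on the α face, or the hindered tetrasubstituted enone may not react. The fallback sets out from 11 and returns at 13, bypassing step 7 as well. Luche reduction (NaBH4, CeCl3, MeOH) would give the 6β‑allylic alcohol F6 (a 6α‑epimer would be returned to 11 with MnO2). Hydroxyl‑directed epoxidation with VO(acac)2 and tBuOOH delivers oxygen syn to the hydroxyl and would give the epoxy alcohol F7 (identical with F5), which is rearranged with BF3·OEt2 as above to 13.

**Further compounds**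

F1 | step 4 | 3‑methyl‑2‑vinylcyclopent‑2‑en‑1‑one | C=CC1=C(C)CCC1=O
F2 | step 4 | ethyl 2‑(2‑methyl‑5‑oxocyclopent‑1‑en‑1‑yl)‑1‑[(E)‑2‑(tert‑butyldimethylsilyloxy)vinyl]cyclopropane‑1‑carboxylate, alkenyl groups cis (not isolated) | CCOC(=O)[C@]1(/C=C/O[Si](C)(C)C(C)(C)C)C[C@H]1C2=C(C)CCC2=O
F3 | step 4 | bicyclic enone: C4 ketone, C5=C6, C8=C9 with 8‑CO2Et, 10α‑OTBS, 1β‑methyl | CC(C)(C)[Si](C)(C)O[C@@H]1C=C(C(=O)OCC)CC=C2[C@]1(C)CCC2=O
F4 | step 4 | tertiary allylic alcohol: F3 with C4(OH)(isopropyl), either C4 epimer | CC(C)(C)[Si](C)(C)O[C@@H]1C=C(C(=O)OCC)CC=C2[C@]1(C)CCC2(O)C(C)C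
F5 | step 7 | cis‑epoxy alcohol: 4β,5β‑epoxide, 6β‑OH, 8‑CO2Et, 10α‑OTBS | CC(C)(C)[Si](C)(C)O[C@@H]1C=C(C(=O)OCC)C[C@@H](O)[C@@]23[C@]1(C)CC[C@@]2(O3)C(C)C
F6 | step 6 | 6β‑allylic alcohol: C4=C5 with isopropyl on C4, 6β‑OH, 8‑CO2Et, 10α‑OTBS | CC(C)(C)[Si](C)(C)O[C@@H]1C=C(C(=O)OCC)C[C@@H](O)C=2[C@]1(C)CCC=2C(C)C
F7 | step 6 | cis‑epoxy alcohol: 4β,5β‑epoxide, 6β‑OH, 8‑CO2Et, 10α‑OTBS (same structure as F5) | CC(C)(C)[Si](C)(C)O[C@@H]1C=C(C(=O)OCC)C[C@@H](O)[C@@]23[C@]1(C)CC[C@@]2(O3)C(C)C
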